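**Assumption (one line):** ring atoms are numbered germacrane-style (C1–C3 = CH2 chain, C4 = C(OH)CH3, C5 = CH–O-isobutyryl, C6 = lactone O–CH, C7 = lactone CH, C8 = CH–O-2-methylbutanoyl, C9 = C=O, C10 = CH–CH3, C11=C13 = exocyclic methylene, C12 = lactone C=O), so the target is (4S,5R,6S,7S,8R,10R) with an (R)-2-methylbutanoate; the (R)-acid is treated as not cheaply available and is made; in 36–40 the Me2NCH2 group is drawn trans to the C7–C8 bond (major epimer, centre erased in step 27) and the C1=C2 geometry of 37 is left open (erased in step 25).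

## Retrosynthetic overview

1. Target ⇐ C9 oxidation and unmasking of the α-methylene lactone; the ten-membered carbocycle ⇐ ring-closing metathesis at C1=C2 of a seco-diene (methylene lactone masked as its Me2NH adduct), then hydrogenation.
2. Seco-diene ⇐ Zn-Barbier coupling (C7–C8) of bromomethyl-butenolide 32 (C2–C7, C11–C13) with α-silyloxy aldehyde 15 (C8–C10, C1), then esterification with (R)-2-methylbutanoic acid 7.
3. 32 ⇐ Evans glycolate syn-aldol with an ynal (C5, C6), chelation-controlled MeMgBr addition (C4), Red-Al/I2 and Pd-carbonylative lactonisation.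
4. 15 ⇐ Brown (Z)-crotylboration of PMBOCH2CHO (C9, C10); 7 ⇐ Evans methylation.
5. Ring order: butenolide first (step 19), ten-membered carbocycle last (step 24).

## Route

**Branch 1: (R)-2-methylbutanoic acid**

Step 1
Reactants: 1 (R)-4-benzyloxazolidin-2-one; 2 butanoyl chloride
Product: 3 (R)-4-benzyl-3-butanoyloxazolidin-2-one
Conditions: Et3N, DMAP (cat.), CH2Cl2, 0 °C → rt
Reagents that add atoms: none
Why: DMAP-catalysed N-acylation of the oxazolidinone by the acid chloride attaches the Evans auxiliary without creating a stereocentre.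

Step 2
Reactants: 3 (R)-4-benzyl-3-butanoyloxazolidin-2-one
Product: 5 (R)-4-benzyl-3-[(R)-2-methylbutanoyl]oxazolidin-2-one, via sodium Z-enolate 4 (not isolated)
Conditions: NaHMDS, THF, −78 °C; MeI, −78 → −40 °C
Reagents that add atoms: iodomethane, CI
Why: Evans asymmetric alkylation, in which the chelated Z-enolate is methylated on the face opposite the benzyl group to set the (R) α-centre.

Step 3
Reactants: 5 (R)-4-benzyl-3-[(R)-2-methylbutanoyl]oxazolidin-2-one
Product: 7 (R)-2-methylbutanoic acid, via lithium percarboxylate 6 (not isolated)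
Conditions: LiOH, 30% H2O2, THF/H2O, 0 °C; Na2SO3; HCl
Reagents that add atoms: hydrogen peroxide, OO
Why: LiOOH attacks the exocyclic imide carbonyl selectively and without α-epimerisation (Evans hydrolysis), sulfite reduces the percarboxylate, and auxiliary 1 is recovered.

**Branch 2: aldehyde 15 (C8–C10, C1)**

Step 4
Reactants: 8 (Z)-but-2-ene-1,4-diol
Product: 9 (Z)-1,4-bis(4-methoxybenzyloxy)but-2-ene
Conditions: NaH, PMBCl, Bu4NI (cat.), DMF, 0 °C → rt
Reagents that add atoms: 4-methoxybenzyl chloride, COc1ccc(CCl)cc1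
Why: Double Williamson etherification of the cheap symmetric diol.

Step 5
Reactants: 9 (Z)-1,4-bis(4-methoxybenzyloxy)but-2-ene
Product: 11 2-(4-methoxybenzyloxy)acetaldehyde, via secondary ozonide 10 (not isolated)
Conditions: O3, CH2Cl2, −78 °C (Sudan III end-point); PPh3, −78 °C → rt
Reagents that add atoms: ozone, [O-][O+]=O
Why: Ozonolysis with reductive work-up cleaves the symmetric alkene into two equivalents of the aldehyde.

Step 6
Reactants: 11 2-(4-methoxybenzyloxy)acetaldehyde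
Product: 12 (2S,3R)-1-(4-methoxybenzyloxy)-3-methylpent-4-en-2-ol
Conditions: cis-2-butene, KOtBu, n-BuLi, THF, −78 → −45 °C; (−)-Ipc2BOMe [from (+)-α-pinene], −78 °C; BF3·OEt2; 11, −78 °C; NaOH, H2O2
Reagents that add atoms: cis-2-butene, C/C=C\C
Why: Brown asymmetric crotylboration, in which the (Z)-crotylborane reacts through a closed chair transition state to give the syn adduct and the Ipc groups direct Si-face attack, setting C9 (S) and C10 (R).

Step 7
Reactants: 12 (2S,3R)-1-(4-methoxybenzyloxy)-3-methylpent-4-en-2-ol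
Product: 13 tert-butyl{[(2S,3R)-1-(4-methoxybenzyloxy)-3-methylpent-4-en-2-yl]oxy}dimethylsilane
Conditions: TBSOTf, 2,6-lutidine, CH2Cl2, −78 → 0 °C
Reagents that add atoms: tert-butyldimethylsilyl triflate, CC(C)(C)[Si](C)(C)OS(=O)(=O)C(F)(F)F
Why: Silylation of the secondary alcohol gives a non-chelating C9 protecting group that survives to step 28.

Step 8
Reactants: 13 tert-butyl{[(2S,3R)-1-(4-methoxybenzyloxy)-3-methylpent-4-en-2-yl]oxy}dimethylsilane
Product: 14 (2S,3R)-2-(tert-butyldimethylsilyloxy)-3-methylpent-4-en-1-ol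
Conditions: DDQ, CH2Cl2/pH 7 buffer, 0 °C
Reagents that add atoms: none
Why: Oxidative PMB cleavage by DDQ leaves the terminal alkene and the TBS ether untouched.

Step 9
Reactants: 14 (2S,3R)-2-(tert-butyldimethylsilyloxy)-3-methylpent-4-en-1-ol
Product: 15 (2S,3R)-2-(tert-butyldimethylsilyloxy)-3-methylpent-4-enal
Conditions: Dess–Martin periodinane, NaHCO3, CH2Cl2, 0 °C → rt (used crude)
Reagents that add atoms: none
Why: Dess–Martin oxidation under buffered conditions gives the α-silyloxy aldehyde without epimerisation.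

**Branch 3: bromomethyl-butenolide 32 (C2–C7, C11–C13)**

Step 10
Reactants: 1 (R)-4-benzyloxazolidin-2-one; 16 (benzyloxy)acetyl chloride
Product: 17 (R)-4-benzyl-3-[(benzyloxy)acetyl]oxazolidin-2-one
Conditions: Et3N, DMAP (cat.), CH2Cl2, 0 °C → rt
Reagents that add atoms: none
Why: N-acylation gives the Evans glycolate imide, whose benzyl ether later serves as the chelating group at C5.

Step 11
Reactants: 18 tert-butyldimethyl(prop-2-yn-1-yloxy)silane
Product: 20 4-(tert-butyldimethylsilyloxy)but-2-ynal, via lithium acetylide 19 (not isolated)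
Conditions: n-BuLi, THF, −78 °C; DMF, −78 → 0 °C; inverse quench into aq. KH2PO4
Reagents that add atoms: N,N-dimethylformamide, CN(C)C=O
Why: Formylation of the lithium acetylide with DMF; the buffered inverse quench prevents amine addition to the ynal.

Step 12
Reactants: 17 (R)-4-benzyl-3-[(benzyloxy)acetyl]oxazolidin-2-one; 20 4-(tert-butyldimethylsilyloxy)but-2-ynal
Product: 22 (R)-4-benzyl-3-[(2R,3S)-2-(benzyloxy)-6-(tert-butyldimethylsilyloxy)-3-hydroxyhex-4-ynoyl]oxazolidin-2-one, via dibutylboron Z-enolate 21 (not isolated)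
Conditions: Bu2BOTf, Et3N, CH2Cl2, −78 → 0 °C; 20, −78 → 0 °C; pH 7 buffer, MeOH, H2O2
Reagents that add atoms: none
Why: Evans syn-glycolate aldol, in which the Z-boron enolate reacts through a Zimmerman–Traxler chair on the face set by the (R)-auxiliary to fix C5 (R) and C6 (S).

Step 13
Reactants: 22 (R)-4-benzyl-3-[(2R,3S)-2-(benzyloxy)-6-(tert-butyldimethylsilyloxy)-3-hydroxyhex-4-ynoyl]oxazolidin-2-one
Product: 23 (2R,3S)-2-(benzyloxy)-6-(tert-butyldimethylsilyloxy)-3-hydroxy-N-methoxy-N-methylhex-4-ynamide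
Conditions: MeNH(OMe)·HCl, AlMe3, CH2Cl2, −20 → 0 °C; Rochelle salt
Reagents that add atoms: N,O-dimethylhydroxylamine hydrochloride, CNOC.Cl
Why: Weinreb transamidation by the aluminium amide, assisted by the free β-hydroxyl, removes the auxiliary without touching the stereocentres.

Step 14
Reactants: 23 (2R,3S)-2-(benzyloxy)-6-(tert-butyldimethylsilyloxy)-3-hydroxy-N-methoxy-N-methylhex-4-ynamide
Product: 24 (2R,3S)-2-(benzyloxy)-6-(tert-butyldimethylsilyloxy)-N-methoxy-N-methyl-3-(triethylsilyloxy)hex-4-ynamide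
Conditions: TESCl, imidazole, DMF, 0 °C → rt
Reagents that add atoms: chlorotriethylsilane, CC[Si](Cl)(CC)CC
Why: Silylation turns the C6 oxygen into a bulky non-chelating group so that only the C5 benzyl ether can chelate in step 16.

Step 15
Reactants: 24 (2R,3S)-2-(benzyloxy)-6-(tert-butyldimethylsilyloxy)-N-methoxy-N-methyl-3-(triethylsilyloxy)hex-4-ynamide
Product: 25 (5R,6S)-5-(benzyloxy)-9-(tert-butyldimethylsilyloxy)-6-(triethylsilyloxy)non-1-en-7-yn-4-one
Conditions: allylMgBr, THF, −78 °C; sat. aq. NH4Cl at −78 °C (used at once)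
Reagents that add atoms: allylmagnesium bromide, C=CC[Mg]Br
Why: Weinreb ketone synthesis, in which the chelated tetrahedral adduct prevents over-addition and the cold quench keeps the β,γ-unsaturated ketone from conjugating.

Step 16
Reactants: 25 (5R,6S)-5-(benzyloxy)-9-(tert-butyldimethylsilyloxy)-6-(triethylsilyloxy)non-1-en-7-yn-4-one
Product: 26 (4S,5R,6S)-5-(benzyloxy)-9-(tert-butyldimethylsilyloxy)-4-methyl-6-(triethylsilyloxy)non-1-en-7-yn-4-ol
Conditions: MeMgBr, CH2Cl2/Et2O, −78 °C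
Reagents that add atoms: methylmagnesium bromide, C[Mg]Br
Why: Cram-chelate-controlled Grignard addition, in which Mg bridges the ketone and the C5 benzyloxy oxygen and methyl attacks from the side of C5–H, giving the (4S) tertiary carbinol.

Step 17
Reactants: 26 (4S,5R,6S)-5-(benzyloxy)-9-(tert-butyldimethylsilyloxy)-4-methyl-6-(triethylsilyloxy)non-1-en-7-yn-4-ol
Product: 27 (4S,5R,6S)-5-(benzyloxy)-9-(tert-butyldimethylsilyloxy)-4-methylnon-1-en-7-yne-4,6-diol
Conditions: PPTS (cat.), MeOH/CH2Cl2, 0 °C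
Reagents that add atoms: none
Why: Mild acid methanolysis removes the far more labile secondary TES ether while the primary TBS ether stays.

Step 18
Reactants: 27 (4S,5R,6S)-5-(benzyloxy)-9-(tert-butyldimethylsilyloxy)-4-methylnon-1-en-7-yne-4,6-diol
Product: 29 (4S,5R,6S,7Z)-5-(benzyloxy)-9-(tert-butyldimethylsilyloxy)-8-iodo-4-methylnona-1,7-diene-4,6-diol, via cyclic alkenylaluminate 28 (not isolated)
Conditions: Red-Al, THF, 0 °C → rt; EtOAc; I2, THF, −78 → 0 °C
Reagents that add atoms: iodine, II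
Why: Hydroxyl-directed trans-hydroalumination of the propargylic alcohol places aluminium on the distal alkyne carbon cis to C6, and iodinolysis with retention gives the (Z)-γ-hydroxy vinyl iodide.

Step 19
Reactants: 29 (4S,5R,6S,7Z)-5-(benzyloxy)-9-(tert-butyldimethylsilyloxy)-8-iodo-4-methylnona-1,7-diene-4,6-diol
Product: 30 (5S)-5-[(1R,2S)-1-(benzyloxy)-2-hydroxy-2-methylpent-4-en-1-yl]-3-[(tert-butyldimethylsilyloxy)methyl]furan-2(5H)-one
Conditions: PdCl2(PPh3)2 (5 mol%), CO (1 atm), Et3N, THF, 45 °C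
Reagents that add atoms: carbon monoxide, [C-]#[O+]
Why: Palladium-catalysed carbonylative lactonisation (oxidative addition, CO insertion, capture of the acyl-palladium by the cis C6 hydroxyl) forms the butenolide without touching C6.

Step 20
Reactants: 30 (5S)-5-[(1R,2S)-1-(benzyloxy)-2-hydroxy-2-methylpent-4-en-1-yl]-3-[(tert-butyldimethylsilyloxy)methyl]furan-2(5H)-one
Product: 31 (5S)-5-[(1R,2S)-1-(benzyloxy)-2-hydroxy-2-methylpent-4-en-1-yl]-3-(hydroxymethyl)furan-2(5H)-one
Conditions: HF·pyridine, pyridine, THF, 0 °C → rt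
Reagents that add atoms: none
Why: Buffered fluoride desilylation frees the primary allylic alcohol under conditions too mild to epimerise the butenolide γ-centre.

Step 21
Reactants: 31 (5S)-5-[(1R,2S)-1-(benzyloxy)-2-hydroxy-2-methylpent-4-en-1-yl]-3-(hydroxymethyl)furan-2(5H)-one
Product: 32 (5S)-5-[(1R,2S)-1-(benzyloxy)-2-hydroxy-2-methylpent-4-en-1-yl]-3-(bromomethyl)furan-2(5H)-one
Conditions: CBr4, PPh3, CH2Cl2, 0 °C
Reagents that add atoms: carbon tetrabromide, BrC(Br)(Br)Br
Why: Appel bromination converts the primary allylic alcohol selectively, the hindered tertiary alcohol being inert.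

**Fragment union and end game**

Step 22
Reactants: 32 (5S)-5-[(1R,2S)-1-(benzyloxy)-2-hydroxy-2-methylpent-4-en-1-yl]-3-(bromomethyl)furan-2(5H)-one; 15 (2S,3R)-2-(tert-butyldimethylsilyloxy)-3-methylpent-4-enal
Product: 34 (4R,5S)-5-[(1R,2S)-1-(benzyloxy)-2-hydroxy-2-methylpent-4-en-1-yl]-4-[(1R,2S,3R)-2-(tert-butyldimethylsilyloxy)-1-hydroxy-3-methylpent-4-en-1-yl]-3-methylideneoxolan-2-one, via allylzinc bromide 33 (not isolated)
Conditions: Zn dust (activated), THF/sat. aq. NH4Cl, 0 °C → rt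
Reagents that add atoms: none
Why: Barbier allylation, in which the ring-locked E-type allylzinc adds at its γ-carbon C7 through a closed chair on the butenolide face anti to the C6 side chain, giving the 6,7-trans methylene lactone and the (8R) carbinol, reinforced by Felkin–Anh control from the α-silyloxy centre.

Step 23
Reactants: 34 seco-alcohol; 7 (R)-2-methylbutanoic acid
Product: 36 13-dimethylamino-11,13-dihydro derivative of the 8-O-[(R)-2-methylbutanoyl] ester of 34, via methylene-lactone ester 35 (not isolated)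
Conditions: EDC·HCl, DMAP, CH2Cl2, 0 °C → rt; then Me2NH (2 M in THF), rt
Reagents that add atoms: dimethylamine, CNC
Why: Steglich esterification acylates only the secondary C8 hydroxyl, and the aza-Michael addition of Me2NH then masks the methylene lactone so that it cannot take part in metathesis or be hydrogenated.

Step 24
Reactants: 36 amino-ester seco-diene
Product: 37 ten-membered C1=C2 cycloalkene (5-O-benzyl, 9-O-TBS, 8-O-(R)-2-methylbutanoyl, 13-dimethylamino-11,13-dihydro lactone; E/Z mixture)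
Conditions: p-TsOH·H2O (1.05 equiv), CH2Cl2; Hoveyda–Grubbs II (15 mol%), toluene (1 mM), 80 °C; aq. NaHCO3
Reagents that add atoms: none
Why: Ring-closing metathesis of the C4 allyl and C10 vinyl termini closes the carbocycle with loss of ethene, the amine being protonated so that it cannot ligate ruthenium, and the alkene geometry is irrelevant because the olefin is saturated next.

Step 25
Reactants: 37 ten-membered cycloalkene
Product: 38 saturated 5-hydroxy macrocycle (9-O-TBS, 8-O-(R)-2-methylbutanoyl, 13-dimethylamino-11,13-dihydro lactone)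
Conditions: H2 (3 atm), 20% Pd(OH)2/C, EtOAc/AcOH, rt
Reagents that add atoms: none
Why: Heterogeneous hydrogenation saturates C1=C2 and hydrogenolyses the C5 benzyl ether in one operation, the acetic acid keeping the amine protonated so that it does not inhibit debenzylation.

Step 26
Reactants: 38 saturated 5-hydroxy macrocycle
Product: 39 5-O-isobutyryl macrocycle (9-O-TBS, 13-dimethylamino-11,13-dihydro lactone)
Conditions: isobutyric anhydride, Et3N, DMAP, CH2Cl2, rt
Reagents that add atoms: isobutyric anhydride, CC(C)C(=O)OC(=O)C(C)C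
Why: DMAP-catalysed acylation esterifies the secondary C5 hydroxyl while the tertiary C4 hydroxyl does not react.

Step 27
Reactants: 39 5-O-isobutyryl amino-lactone
Product: 41 9-O-TBS α-methylene lactone, via trimethylammonium iodide 40 (not isolated)
Conditions: MeI, MeOH, rt; evaporate; sat. aq. NaHCO3/CH2Cl2, rt
Reagents that add atoms: none
Why: Quaternisation followed by Hofmann-type E1cB elimination regenerates the exocyclic methylene, done while C9 is still a silyl ether so that no ketone α-centre is exposed to base.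

Step 28
Reactants: 41 9-O-TBS α-methylene lactone
Product: 42 (9S)-9-hydroxy precursor of the target
Conditions: HF·pyridine, THF, 0 °C → rt
Reagents that add atoms: none
Why: Acidic fluoride desilylation frees the C9 alcohol without the basic conditions that would promote C8→C9 acyl migration.

Step 29
Reactants: 42 (9S)-9-hydroxy precursor
Product: 43 CNP0071420.1
Conditions: Dess–Martin periodinane, NaHCO3, CH2Cl2, 0 °C → rt
Reagents that add atoms: none
Why: Dess–Martin oxidation converts the secondary C9 alcohol to the ketone under neutral conditions that leave the tertiary alcohol, both esters, the methylene lactone and the C8/C10 α-centres intact.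

## Compound list

1 | (R)-4-benzyloxazolidin-2-one | O=C1N[C@H](Cc2ccccc2)CO1 | starting material
2 | butanoyl chloride | CCCC(Cl)=O | starting material
3 | (R)-4-benzyl-3-butanoyloxazolidin-2-one | CCCC(=O)N1[C@H](Cc2ccccc2)COC1=O | intermediate
4 | sodium Z-enolate of 3 | CC/C=C(\[O-])N1[C@H](Cc2ccccc2)COC1=O.[Na+] | intermediate
5 | (R)-4-benzyl-3-[(R)-2-methylbutanoyl]oxazolidin-2-one | CC[C@@H](C)C(=O)N1[C@H](Cc2ccccc2)COC1=O | intermediate
6 | lithium (R)-2-methylbutaneperoxoate | CC[C@@H](C)C(=O)O[O-].[Li+] | intermediate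
7 | (R)-2-methylbutanoic acid | CC[C@@H](C)C(=O)O | intermediate
8 | (Z)-but-2-ene-1,4-diol | OC/C=C\CO | starting material
9 | (Z)-1,4-bis(4-methoxybenzyloxy)but-2-ene | COc1ccc(COC/C=C\COCc2ccc(OC)cc2)cc1 | intermediate
10 | 3,5-bis[(4-methoxybenzyloxy)methyl]-1,2,4-trioxolane | COc1ccc(COCC2OOC(COCc3ccc(OC)cc3)O2)cc1 | intermediate
11 | 2-(4-methoxybenzyloxy)acetaldehyde | COc1ccc(COCC=O)cc1 | intermediate
12 | (2S,3R)-1-(4-methoxybenzyloxy)-3-methylpent-4-en-2-ol | COc1ccc(COC[C@@H](O)[C@H](C)C=C)cc1 | intermediate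
13 | tert-butyl{[(2S,3R)-1-(4-methoxybenzyloxy)-3-methylpent-4-en-2-yl]oxy}dimethylsilane | COc1ccc(COC[C@@H](O[Si](C)(C)C(C)(C)C)[C@H](C)C=C)cc1 | intermediate
14 | (2S,3R)-2-(tert-butyldimethylsilyloxy)-3-methylpent-4-en-1-ol | OC[C@@H](O[Si](C)(C)C(C)(C)C)[C@H](C)C=C | intermediate
15 | (2S,3R)-2-(tert-butyldimethylsilyloxy)-3-methylpent-4-enal | O=C[C@@H](O[Si](C)(C)C(C)(C)C)[C@H](C)C=C | intermediate
16 | (benzyloxy)acetyl chloride | O=C(Cl)COCc1ccccc1 | starting material
17 | (R)-4-benzyl-3-[(benzyloxy)acetyl]oxazolidin-2-one | O=C(COCc1ccccc1)N1[C@H](Cc2ccccc2)COC1=O | intermediate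
18 | tert-butyldimethyl(prop-2-yn-1-yloxy)silane | C#CCO[Si](C)(C)C(C)(C)C | starting material
19 | lithium acetylide of 18 | [Li]C#CCO[Si](C)(C)C(C)(C)C | intermediate
20 | 4-(tert-butyldimethylsilyloxy)but-2-ynal | O=CC#CCO[Si](C)(C)C(C)(C)C | intermediate
21 | dibutylboron Z-enolate of 17 | CCCCB(CCCC)O/C(=C\OCc1ccccc1)N1[C@H](Cc2ccccc2)COC1=O | intermediate
22 | (R)-4-benzyl-3-[(2R,3S)-2-(benzyloxy)-6-(tert-butyldimethylsilyloxy)-3-hydroxyhex-4-ynoyl]oxazolidin-2-one | O=C(N1[C@H](Cc2ccccc2)COC1=O)[C@H](OCc1ccccc1)[C@@H](O)C#CCO[Si](C)(C)C(C)(C)C | intermediate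
23 | (2R,3S)-2-(benzyloxy)-6-(tert-butyldimethylsilyloxy)-3-hydroxy-N-methoxy-N-methylhex-4-ynamide | CON(C)C(=O)[C@H](OCc1ccccc1)[C@@H](O)C#CCO[Si](C)(C)C(C)(C)C | intermediate
24 | (2R,3S)-2-(benzyloxy)-6-(tert-butyldimethylsilyloxy)-N-methoxy-N-methyl-3-(triethylsilyloxy)hex-4-ynamide | CON(C)C(=O)[C@H](OCc1ccccc1)[C@@H](O[Si](CC)(CC)CC)C#CCO[Si](C)(C)C(C)(C)C | intermediate
25 | (5R,6S)-5-(benzyloxy)-9-(tert-butyldimethylsilyloxy)-6-(triethylsilyloxy)non-1-en-7-yn-4-one | C=CCC(=O)[C@H](OCc1ccccc1)[C@@H](O[Si](CC)(CC)CC)C#CCO[Si](C)(C)C(C)(C)C | intermediate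
26 | (4S,5R,6S)-5-(benzyloxy)-9-(tert-butyldimethylsilyloxy)-4-methyl-6-(triethylsilyloxy)non-1-en-7-yn-4-ol | C=CC[C@](C)(O)[C@H](OCc1ccccc1)[C@@H](O[Si](CC)(CC)CC)C#CCO[Si](C)(C)C(C)(C)C | intermediate
27 | (4S,5R,6S)-5-(benzyloxy)-9-(tert-butyldimethylsilyloxy)-4-methylnon-1-en-7-yne-4,6-diol | C=CC[C@](C)(O)[C@H](OCc1ccccc1)[C@@H](O)C#CCO[Si](C)(C)C(C)(C)C | intermediate
28 | sodium cyclic (E)-alkenylaluminate of 27 (five-membered O–Al–C=C chelate; tertiary OH also metalated in the flask) | C=CC[C@](C)(O)[C@H](OCc1ccccc1)[C@H]1O[Al-](OCCOC)(OCCOC)C(CO[Si](C)(C)C(C)(C)C)=C1.[Na+] | intermediate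
29 | (4S,5R,6S,7Z)-5-(benzyloxy)-9-(tert-butyldimethylsilyloxy)-8-iodo-4-methylnona-1,7-diene-4,6-diol | C=CC[C@](C)(O)[C@H](OCc1ccccc1)[C@@H](O)/C=C(\I)CO[Si](C)(C)C(C)(C)C | intermediate
30 | (5S)-5-[(1R,2S)-1-(benzyloxy)-2-hydroxy-2-methylpent-4-en-1-yl]-3-[(tert-butyldimethylsilyloxy)methyl]furan-2(5H)-one | C=CC[C@](C)(O)[C@H](OCc1ccccc1)[C@H]1OC(=O)C(CO[Si](C)(C)C(C)(C)C)=C1 | intermediate
31 | (5S)-5-[(1R,2S)-1-(benzyloxy)-2-hydroxy-2-methylpent-4-en-1-yl]-3-(hydroxymethyl)furan-2(5H)-one | C=CC[C@](C)(O)[C@H](OCc1ccccc1)[C@H]1OC(=O)C(CO)=C1 | intermediate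
32 | (5S)-5-[(1R,2S)-1-(benzyloxy)-2-hydroxy-2-methylpent-4-en-1-yl]-3-(bromomethyl)furan-2(5H)-one | C=CC[C@](C)(O)[C@H](OCc1ccccc1)[C@H]1OC(=O)C(CBr)=C1 | intermediate
33 | allylzinc bromide from 32 | C=CC[C@](C)(O)[C@H](OCc1ccccc1)[C@H]1OC(=O)C(C[Zn]Br)=C1 | intermediate
34 | (4R,5S)-5-[(1R,2S)-1-(benzyloxy)-2-hydroxy-2-methylpent-4-en-1-yl]-4-[(1R,2S,3R)-2-(tert-butyldimethylsilyloxy)-1-hydroxy-3-methylpent-4-en-1-yl]-3-methylideneoxolan-2-one | C=C1C(=O)O[C@H]([C@@H](OCc2ccccc2)[C@@](C)(O)CC=C)[C@H]1[C@@H](O)[C@@H](O[Si](C)(C)C(C)(C)C)[C@H](C)C=C | intermediate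
35 | 8-O-[(R)-2-methylbutanoyl] ester of 34 (all other centres as in 34) | C=C1C(=O)O[C@H]([C@@H](OCc2ccccc2)[C@@](C)(O)CC=C)[C@H]1[C@@H](OC(=O)[C@H](C)CC)[C@@H](O[Si](C)(C)C(C)(C)C)[C@H](C)C=C | intermediate
36 | 13-dimethylamino-11,13-dihydro derivative of 35 (Me2NCH2 at C11 trans to the C7–C8 bond) | CN(C)C[C@@H]1C(=O)O[C@H]([C@@H](OCc2ccccc2)[C@@](C)(O)CC=C)[C@H]1[C@@H](OC(=O)[C@H](C)CC)[C@@H](O[Si](C)(C)C(C)(C)C)[C@H](C)C=C | intermediate
37 | ten-membered C1=C2 cycloalkene from 36 (5-O-benzyl, 9-O-TBS, 8-O-(R)-2-methylbutanoyl, 13-dimethylamino-11,13-dihydro lactone; E/Z mixture) | CN(C)C[C@@H]1C(=O)O[C@H]2[C@H]1[C@@H](OC(=O)[C@H](C)CC)[C@@H](O[Si](C)(C)C(C)(C)C)[C@H](C)C=CC[C@](C)(O)[C@@H]2OCc1ccccc1 | intermediate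
38 | saturated 5-hydroxy macrocycle (9-O-TBS, 8-O-(R)-2-methylbutanoyl, 13-dimethylamino-11,13-dihydro lactone) | CN(C)C[C@@H]1C(=O)O[C@H]2[C@H]1[C@@H](OC(=O)[C@H](C)CC)[C@@H](O[Si](C)(C)C(C)(C)C)[C@H](C)CCC[C@](C)(O)[C@@H]2O | intermediate
39 | 5-O-isobutyryl derivative of 38 | CN(C)C[C@@H]1C(=O)O[C@H]2[C@H]1[C@@H](OC(=O)[C@H](C)CC)[C@@H](O[Si](C)(C)C(C)(C)C)[C@H](C)CCC[C@](C)(O)[C@@H]2OC(=O)C(C)C | intermediate
40 | 13-trimethylammonium iodide of 39 | C[N+](C)(C)C[C@@H]1C(=O)O[C@H]2[C@H]1[C@@H](OC(=O)[C@H](C)CC)[C@@H](O[Si](C)(C)C(C)(C)C)[C@H](C)CCC[C@](C)(O)[C@@H]2OC(=O)C(C)C.[I-] | intermediate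
41 | 9-O-TBS ether of the (9S)-9-hydroxy precursor (α-methylene lactone restored) | C=C1C(=O)O[C@H]2[C@H]1[C@@H](OC(=O)[C@H](C)CC)[C@@H](O[Si](C)(C)C(C)(C)C)[C@H](C)CCC[C@](C)(O)[C@@H]2OC(=O)C(C)C | intermediate
42 | (9S)-9-hydroxy precursor (9-deoxo-9-hydroxy target) | C=C1C(=O)O[C@H]2[C@H]1[C@@H](OC(=O)[C@H](C)CC)[C@@H](O)[C@H](C)CCC[C@](C)(O)[C@@H]2OC(=O)C(C)C | intermediate
43 | CNP0071420.1 | C=C1C(=O)O[C@H]2[C@H]1[C@@H](OC(=O)[C@H](C)CC)C(=O)[C@H](C)CCC[C@](C)(O)[C@@H]2OC(=O)C(C)C | target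

## Step count and risks

Total step count: 29. Longest linear sequence: 19 steps (18 → 43, steps 11–29). The other paths are 19 (via 17), 14 (branch 2) and 10 (branch 1).

**Step 24 (ring-closing metathesis).** A ten-membered ring with a hindered, branched vinyl partner may give mostly oligomers or stall. The fallback sets out from 32 and 14 and comes back at 37. It makes the C1=C2 bond intermolecularly and closes the ring at C7–C8 instead. Cross-metathesis of 32 with excess 14 (Hoveyda–Grubbs II, CH2Cl2, 40 °C) gives the E-configured bromo alcohol F4. Dess–Martin oxidation gives the bromo aldehyde F5. Slow addition of F5 to activated zinc in THF/aq. NH4Cl at high dilution (or CrCl2 in DMF) forms the allylzinc bromide F6, which closes the ring in an intramolecular Barbier macrocyclisation to the macrocyclic homoallylic alcohol F7. Esterification with 7 (EDC, DMAP) gives the ester F8, and addition of Me2NH gives 37 as its E isomer, which enters step 25.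

**Step 22 (Barbier coupling).** The allylzinc may be protonated (simple reduction of the bromide) or the diastereoselectivity at C7/C8 may be low in the aqueous medium. The fallback sets out from 32 and comes back at 34. Palladium-catalysed borylation of 32 (B2pin2, Pd2(dba)3, DMSO, 50 °C) gives the allyl pinacolboronate F3. Thermal allylboration of 15 with F3 (toluene, rt → 50 °C, then aqueous work-up) passes through the same closed chair with no reducing metal and gives 34.

**Step 16 (chelation-controlled methyl addition).** The β,γ-unsaturated ketone 25 may enolise or conjugate under MeMgBr, and chelation control may erode. The fallback sets out from 24 and comes back at 26. It reverses the order in which the two carbon groups arrive at C4. MeMgBr on 24 (THF, 0 °C) gives the robust methyl ketone F1. Corey–Chaykovsky epoxidation (Me3S+ I−, KHMDS, THF, −20 °C) under Felkin–Anh control gives the 2-methyloxirane F2, in which the ylide carbon is the future C3. Copper-catalysed opening of F2 at its CH2 terminus with vinylmagnesium bromide (CuI, THF, −30 °C) gives 26.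

## Further compounds

F1 | step 16 | (3R,4S)-3-(benzyloxy)-7-(tert-butyldimethylsilyloxy)-4-(triethylsilyloxy)hept-5-yn-2-one | CC(=O)[C@H](OCc1ccccc1)[C@@H](O[Si](CC)(CC)CC)C#CCO[Si](C)(C)C(C)(C)C
F2 | step 16 | 2-methyloxirane from F1 (C4 configured as in 26; epoxide CH2 = C3) | C[C@]1(CO1)[C@H](OCc2ccccc2)[C@@H](O[Si](CC)(CC)CC)C#CCO[Si](C)(C)C(C)(C)C
F3 | step 22 | (5S)-5-[(1R,2S)-1-(benzyloxy)-2-hydroxy-2-methylpent-4-en-1-yl]-3-[(4,4,5,5-tetramethyl-1,3,2-dioxaborolan-2-yl)methyl]furan-2(5H)-one | C=CC[C@](C)(O)[C@H](OCc1ccccc1)[C@H]1OC(=O)C(CB2OC(C)(C)C(C)(C)O2)=C1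
F4 | step 24 | E cross-metathesis product of 32 and 14 (bromomethyl-butenolide with C8 primary alcohol) | OC[C@@H](O[Si](C)(C)C(C)(C)C)[C@H](C)/C=C/C[C@](C)(O)[C@H](OCc1ccccc1)[C@H]1OC(=O)C(CBr)=C1
F5 | step 24 | C8 aldehyde from F4 | O=C[C@@H](O[Si](C)(C)C(C)(C)C)[C@H](C)/C=C/C[C@](C)(O)[C@H](OCc1ccccc1)[C@H]1OC(=O)C(CBr)=C1
F6 | step 24 | allylzinc bromide from F5 | O=C[C@@H](O[Si](C)(C)C(C)(C)C)[C@H](C)/C=C/C[C@](C)(O)[C@H](OCc1ccccc1)[C@H]1OC(=O)C(C[Zn]Br)=C1
F7 | step 24 | macrocyclic (1E)-8-hydroxy α-methylene lactone (5-O-benzyl, 9-O-TBS) | C=C1C(=O)O[C@H]2[C@H]1[C@@H](O)[C@@H](O[Si](C)(C)C(C)(C)C)[C@H](C)/C=C/C[C@](C)(O)[C@@H]2OCc1ccccc1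
F8 | step 24 | 8-O-[(R)-2-methylbutanoyl] ester of F7 | C=C1C(=O)O[C@H]2[C@H]1[C@@H](OC(=O)[C@H](C)CC)[C@@H](O[Si](C)(C)C(C)(C)C)[C@H](C)/C=C/C[C@](C)(O)[C@@H]2OCc1ccccc1
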